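The data were generated by integration from invented constants, and the scatter is random.

You have 3 questions about two flasks, and the earlier runs report Q and nothing else.

| flask | Z | L | temperature | remark | time |
|---|---|---|---|---|---|
| red | 0.50 M | 1.2 equiv | 40 °C | run made earlier |  |
| ochre | 1.1 M | 1.2 equiv | 73 °C | run made earlier |  |
| blue | 1.7 M | 1.2 equiv | 40 °C | run made earlier |  |
| summer | 0.60 M | 1.20 equiv |  | at 25 °C throughout | 15 min |
| autumn | 2.0 M | 1.20 equiv |  | at 25 °C until 8.0 min, from then on at 85 °C | 15 min |

- red (time / min: Q / %): 0.667: 4.4; 1.33: 7.0; 2.50: 13.3; 3.00: 15.6; 4.00: 19.5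
- ochre (time / s: Q / %): 10.0: 12.0; 15.0: 17.2; 30.0: 28.5; 40.0: 34.8
- blue (time / min: Q / %): 0.333: 3.3; 0.500: 4.8; 1.00: 10.4; 2.00: 18.0; 4.00: 30.5

(each reading ± 0.3 percentage points)

* which of the two ends with the higher amount of Q, in percent of the Z charged ("neither" if they lie within 2 percentage points) (summer / autumn / neither)
* Q at the end, in percent of the Z charged, summer
* Q at the end, in percent of the Z charged, autumn

- the numbers in the tables scatter with a standard deviation of 0.3 percentage points
- where the amount of Z changes, what is given in equivalents or mol% on it follows

Work with the fraction left, not the fraction made. Suppose for the moment that Q is the one outlet of Z. Then each reading gives a constant: the natural logarithm of one over the fraction not yet Q, divided by the time. The last readings give 0.0542 min⁻¹ for red, 0.0910 min⁻¹ for blue and 0.642 min⁻¹ for ochre. Red and blue share a temperature and their equivalents of L, so Z and L rise together between them, and the rise from red to blue reads as an exponent of 0.423 on the overall concentration, which these runs do not split between Z and L. Rounding that exponent to 0.5 for this one step, ochre against red reads as an activation energy of 56.7 kJ mol⁻¹.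

Carrying both to autumn's start gives 0.0326 min⁻¹. Call this the Q clock of autumn, the logarithmic rate at which the fraction of Z not yet in Q shrinks.

Now run autumn slowly, by my own reckoning. In the first instants it stands at 25 °C, and over the cold 8.0 min the clock leaves 77.1 % of Z, so about 22.9 % is Q. Then the heat arrives and the clock jumps to 1.50 min⁻¹. Its time of 0.667 min is far shorter than the 7.00 min remaining, so by the end nearly all of Z should be Q. Summer's clock, 0.0196 min⁻¹, is slower than autumn's, and it gives about 25.4 % of Q at the end. The tables hold no reading of Z, so the single outlet stays an assumption.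

The forecast says autumn, with 24 % for summer and 99.5 % for autumn, “assuming no Q loss when hot”.

Summer ends at 24.0 % of Q and autumn at 57.5 %, so autumn leads, but 42 percentage points below the forecast's figure.

    Z + L → Q, rate k1*[Z]^0.5*[L] (k = 0.0220 M⁻⁰·⁵ min⁻¹, Ea = 61.0 kJ mol⁻¹)
    2 Z → E (k = 0.0160 M⁻¹ min⁻¹, Ea = 68.0 kJ mol⁻¹)
    (constants at 25 °C)

In autumn, the rate at which Z goes to Q over that at which it goes to E, a selectivity factor, is 0.58 at the start and 1.2 at 8.06 min, and the flask ends with 42.5 % in E, counted as the Z it holds. So at the change of temperature the clock's 77.1 % of Z stands against 50.4 % in autumn, with Q at 22.6 % and E at 26.9 %. The neighbour flask, autumn read at 6.0 min, shows the same gap: the clock leaves 82.2 % and gives 17.8 % of Q, while the flask holds 18.1 % of Q and only 58.8 % of Z.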